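## Retrosynthetic overview
1. Hanultarin is the mono-(E)-feruloyl ester of (R,R)-secoisolariciresinol. The ferulate is built last: malonic half-ester of one CH2OH of the C2-symmetric diol, then Knoevenagel–Doebner condensation with vanillin.
2. The (R,R)-diol comes from ozonolysis and reduction of an Ireland–Claisen acid. The central C2–C3 bond and both stereocenters form in one [3,3] shift, via a chair TS with an E-alkene and a (Z)-silyl ketene acetal. That combination gives the dl (C2-type) relationship, and the (R)-carbinol sets the absolute sense.
3. The Claisen ester joins protected dihydroferulic acid to (R,E)-5-aryl-pent-3-en-2-ol. That alcohol comes from cross-metathesis of MOM-eugenol with (R)-but-3-en-2-ol.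
4. No ring is built except a transient γ-lactone used for purification. All three aryl rings come from eugenol, dihydroferulic acid and vanillin.

Assumptions: both phenols of the lignan core are protected as MOM ethers until the last step. (R)-But-3-en-2-ol is available in high ee.

## Route

**Step 1**
Reactants: 1 eugenol
Product: 2 MOM-eugenol (4-allyl-2-methoxy-1-(methoxymethoxy)benzene)
Conditions: MOMCl, i-Pr2NEt, CH2Cl2, 0 °C → rt
Reagents that add atoms: MOMCl, COCCl (leaves CH2OCH3)
Why: Williamson-type O-alkylation masks the phenol so it survives LDA, metathesis and LiAlH4 later.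

**Step 2**
Reactants: 2 MOM-eugenol; 3 (R)-but-3-en-2-ol
Product: 4 (2R,3E)-5-[3-methoxy-4-(methoxymethoxy)phenyl]pent-3-en-2-ol
Conditions: Grubbs II (5 mol%), 1,4-benzoquinone (10 mol%), 3 (4 equiv), CH2Cl2, 40 °C
Reagents that add atoms: none (ethylene is lost)
Why: Olefin cross-metathesis gives the thermodynamic E-alkene. The carbinol stereocenter is untouched and will control the Claisen facial selectivity. Benzoquinone suppresses Ru–H isomerization.

**Step 3**
Reactants: 5 dihydroferulic acid (3-(4-hydroxy-3-methoxyphenyl)propanoic acid)
Product: 6 methoxymethyl 3-[3-methoxy-4-(methoxymethoxy)phenyl]propanoate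
Conditions: MOMCl (2.3 equiv), i-Pr2NEt, CH2Cl2, 0 °C → rt
Reagents that add atoms: MOMCl, COCCl
Why: Both the phenol and the carboxylic acid are alkoxymethylated, giving the aryl MOM ether and a MOM ester.

**Step 4**
Reactants: 6
Product: 7 3-[3-methoxy-4-(methoxymethoxy)phenyl]propanoic acid
Conditions: LiOH·H2O, THF/H2O (3:1), rt
Reagents that add atoms: water, O
Why: The activated MOM ester is saponified selectively while the aryl MOM acetal is base-stable.

**Step 5**
Reactants: 4 allylic alcohol; 7 acid
Product: 8 (2R,3E)-5-aryl-pent-3-en-2-yl 3-arylpropanoate (aryl = 3-methoxy-4-(methoxymethoxy)phenyl)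
Conditions: EDC·HCl, DMAP (cat.), CH2Cl2, 0 °C → rt
Reagents that add atoms: none
Why: Steglich esterification is mild, and the carbinol stereocenter is not involved (no C–O cleavage).

**Step 6**
Reactants: 8
Product: 9 (2R,3S,4E)-2,3-bis{[3-methoxy-4-(methoxymethoxy)phenyl]methyl}hex-4-enoic acid
Conditions: LDA (2 equiv), THF/DMPU (4:1), –78 °C; TBSCl; –78 °C → rt, 12 h; then aq. KHSO4 workup
Reagents that add atoms: none (TBSCl only forms a transient silyl ester that is removed on workup)
Why: Ireland–Claisen rearrangement. The THF/DMPU conditions give the (Z)-silyl ketene acetal (CH2Ar cis to OSi). With the E-alkene in a chair TS, both CH2Ar groups are equatorial, which gives the dl (C2-type) relationship. The (R)-carbinol with equatorial methyl fixes the absolute sense and is destroyed as the new E-propenyl group. The 3S label is only a CIP change; spatially this is the R,R arrangement of the diol.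

**Step 7**
Reactants: 9
Product: 10 (3R,4R)-3,4-bis{[3-methoxy-4-(methoxymethoxy)phenyl]methyl}oxolan-2-one (trans-dibenzylbutyrolactone)
Conditions: (i) O3, CH2Cl2/MeOH 3:1, –78 °C; (ii) NaBH4, –78 → 0 °C; (iii) aq. KHSO4 workup, then PPTS (cat.), PhMe, 60 °C
Reagents that add atoms: ozone, [O-][O+]=O (supplies the new CH2–O oxygen)
Why: Ozonolysis is chemoselective for the disubstituted alkyl alkene over the arenes at –78 °C with a stoichiometric endpoint. In situ NaBH4 reduction avoids an epimerizable free aldehyde. The γ-hydroxy acid lactonizes to the crystalline trans-lactone, which can be purified and upgraded in ee. No stereocenter is altered, and trans is thermodynamically favored anyway.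

**Step 8**
Reactants: 10
Product: 11 (2R,3R)-2,3-bis{[3-methoxy-4-(methoxymethoxy)phenyl]methyl}butane-1,4-diol
Conditions: LiAlH4, THF, 0 °C → rt
Reagents that add atoms: none
Why: Hydride reduction of the lactone to the diol leaves the aryl MOM ethers and both stereocenters untouched.

**Step 9**
Reactants: 11 diol (1.0 equiv); 12 Meldrum's acid (0.9 equiv)
Product: 13 mono-[(2R,3R)-4-hydroxy-2,3-bis(arylmethyl)butyl] malonate
Conditions: PhMe, 100 °C, 4 h; the mono-acid is separated from recovered diol and bis-malonate by base extraction and chromatography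
Reagents that add atoms: none (Meldrum's acid is reactant 12; acetone is lost)
Why: Thermal alcoholysis of Meldrum's acid via carboxyketene gives a malonic half-ester. The diol is C2-symmetric, so either OH gives the same compound, and sub-stoichiometric acid limits bis-acylation.

**Step 10**
Reactants: 13; 14 vanillin (1.5 equiv)
Product: 15 bis-MOM hanultarin
Conditions: pyridine, piperidine (0.1 equiv), 80 °C, 12 h
Reagents that add atoms: none (vanillin is reactant 14; H2O and CO2 are lost)
Why: Knoevenagel–Doebner condensation with decarboxylation gives the (E)-feruloyl ester, and the free phenol of vanillin is tolerated. The free CH2OH and the MOM ethers survive.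

**Step 11**
Reactants: 15
Product: 16 hanultarin
Conditions: 3 M HCl, THF/MeOH (1:1), 40 °C, 4–6 h
Reagents that add atoms: none
Why: Acid hydrolysis of the aryl MOM acetals releases the free phenols while the cinnamate ester survives. Any acyl migration to the other CH2OH is degenerate because the diol is C2-symmetric.

## Compound list
1 | eugenol, 4-allyl-2-methoxyphenol | C=CCc1ccc(O)c(OC)c1 | starting material
2 | MOM-eugenol | C=CCc1ccc(OCOC)c(OC)c1 | intermediate
3 | (R)-but-3-en-2-ol | C[C@@H](O)C=C | starting material
4 | (2R,3E)-5-aryl-pent-3-en-2-ol | C[C@@H](O)/C=C/Cc1ccc(OCOC)c(OC)c1 | intermediate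
5 | dihydroferulic acid | OC(=O)CCc1ccc(O)c(OC)c1 | starting material
6 | MOM ester of MOM-protected dihydroferulic acid | COCOC(=O)CCc1ccc(OCOC)c(OC)c1 | intermediate
7 | 3-[3-methoxy-4-(methoxymethoxy)phenyl]propanoic acid | OC(=O)CCc1ccc(OCOC)c(OC)c1 | intermediate
8 | Claisen ester | C[C@@H](OC(=O)CCc1ccc(OCOC)c(OC)c1)/C=C/Cc1ccc(OCOC)c(OC)c1 | intermediate
9 | (2R,3S,4E)-bis(arylmethyl)hex-4-enoic acid | C/C=C/[C@H](Cc1ccc(OCOC)c(OC)c1)[C@@H](Cc1ccc(OCOC)c(OC)c1)C(=O)O | intermediate
10 | (3R,4R)-bis(arylmethyl)-γ-butyrolactone | O=C1OC[C@H](Cc2ccc(OCOC)c(OC)c2)[C@H]1Cc1ccc(OCOC)c(OC)c1 | intermediate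
11 | (2R,3R)-bis(arylmethyl)butane-1,4-diol | OC[C@H](Cc1ccc(OCOC)c(OC)c1)[C@H](CO)Cc1ccc(OCOC)c(OC)c1 | intermediate
12 | Meldrum's acid | CC1(C)OC(=O)CC(=O)O1 | starting material
13 | malonic half-ester of 11 | OC(=O)CC(=O)OC[C@H](Cc1ccc(OCOC)c(OC)c1)[C@H](CO)Cc1ccc(OCOC)c(OC)c1 | intermediate
14 | vanillin | COc1cc(C=O)ccc1O | starting material
15 | bis-MOM hanultarin | COc1cc(/C=C/C(=O)OC[C@H](Cc2ccc(OCOC)c(OC)c2)[C@H](CO)Cc2ccc(OCOC)c(OC)c2)ccc1O | intermediate
16 | hanultarin | COc1cc(/C=C/C(=O)OC[C@H](Cc2ccc(O)c(OC)c2)[C@H](CO)Cc2ccc(O)c(OC)c2)ccc1O | target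

## Totals
- Total steps: 11.
- Longest linear sequence: 9 steps (either 1 → 2 → 4 → 8 → … or 5 → 6 → 7 → 8 → …, then 9 → 10 → 11 → 13 → 15 → 16).

## Three steps most likely to fail
1. **Step 6 (Ireland–Claisen).** The dr depends on the ketene acetal geometry and chair selectivity, and the α-CH2Ar ester may give partial E/Z mixtures.
   - Fallback: build lactone 10 by a different strategy. Make the (R)-β-arylmethyl-γ-butyrolactone by Evans alkylation, reduction and cyclization, then do a trans-selective LDA α-benzylation with the MOM-protected benzyl bromide. Rejoin the route at Step 8.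
2. **Step 9 (statistical mono-malonylation).** Yield is capped at about 50%, and bis-acylation competes.
   - Fallback: differentiate the two OH groups by protecting group instead of statistics. Mono-silylate diol 11 (NaH, TBSCl, THF), run the Meldrum's acid and Doebner sequence on the remaining OH, then remove TBS and MOM together with HCl. Alternatively, use a lipase (CAL-B) with vinyl ferulate on the deprotected diol.
3. **Step 2 (cross-metathesis).** Allylbenzene isomerization, homodimerization of 2 or isomerization of the allylic alcohol to a ketone can lower the yield.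
   - Fallback: make alcohol 4 by a different route. Ozonolyze 2 to the arylacetaldehyde, run an HWE reaction with dimethyl 2-oxopropylphosphonate to give the (E)-enone, then reduce with a chiral Ru–TsDPEN transfer-hydrogenation catalyst of the matching hand to give the (R)-alcohol.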